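**Plan**
- Penibenzophenone C (13) is a benzophenone. One carbon atom, the ketone carbon, bridges C2 of ring A (between C1–CO2Me and C3–OMe) and C1' of ring B (between the oxygens on C2' and C6'). A one-atom C=O bridge of this kind can be supplied as carbon monoxide.
- Retrosynthesis: the acetyl group on O6' is removed, O5 is masked as a benzyl ether and O2'/O6' as MOM ethers, which makes ring B symmetric about its C1'–C4' axis. The bonds C2–C(=O) and C(=O)–C1' are then cut together, giving aryl iodide 3, CO 9 and boronic acid 8.
- Forward: both benzene rings are bought and no ring is built. Ring A iodide (steps 1–2) and ring B boronic acid (steps 3–4) are prepared in parallel and joined through CO in step 5.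
- Endgame: MOM cleavage, acetylation of one of the two equivalent ring B phenols, then hydrogenolysis of the ring A benzyl ether.
- Stereochemistry: the target has no stereocentre. The questions to control are regiochemistry (iodination para to the phenol, lithiation between the two OMOM groups) and chemoselectivity (ketone against biaryl, mono- against diacetate).

Key step: step 5

Remark: the aryl–carbonyl axes of this tetra-ortho-substituted benzophenone are taken to rotate freely at room temperature, so 13 is treated as achiral and the two ring B hydroxyls of 11 as equivalent.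

**Step 1**
Reactants: 1 methyl 3-hydroxy-5-methoxybenzoate
Product: 2 methyl 5-hydroxy-2-iodo-3-methoxybenzoate
Conditions: NIS (1.0 equiv), TsOH·H2O (1.0 equiv), MeCN, 0 °C → rt, dark
Reagents that add atoms: N-iodosuccinimide, O=C1CCC(=O)N1I
Why: Electrophilic aromatic iodination, in which under acidic (non-phenoxide) conditions the free OH is the strongest donor and sends the bulky iodonium equivalent to its para carbon (C6 of 1, also ortho to OMe and so doubly activated), the ester-flanked type of position at which 3,5-dioxygenated benzoates are known to be halogenated.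

**Step 2**
Reactants: 2 methyl 5-hydroxy-2-iodo-3-methoxybenzoate
Product: 3 methyl 5-(benzyloxy)-2-iodo-3-methoxybenzoate
Conditions: BnBr (1.1 equiv), K2CO3, acetone, reflux
Reagents that add atoms: benzyl bromide, BrCc1ccccc1
Why: Williamson ether synthesis, in which the phenoxide formed by K2CO3 displaces bromide from the benzylic halide by SN2 while the aryl iodide and the methyl ester are untouched.

**Step 3**
Reactants: 4 orcinol (5-methylbenzene-1,3-diol, anhydrous)
Product: 5 1,3-bis(methoxymethoxy)-5-methylbenzene
Conditions: NaH (2.4 equiv), MOMCl (2.4 equiv), DMF, 0 °C → rt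
Reagents that add atoms: chloromethyl methyl ether, COCCl
Why: Double Williamson-type O-alkylation of the bis-phenoxide with the reactive α-chloro ether gives acetals that withstand organolithium and carbonate bases and later act as ortho-directing groups.

**Step 4**
Reactants: 5 1,3-bis(methoxymethoxy)-5-methylbenzene
Product: 8 [2,6-bis(methoxymethoxy)-4-methylphenyl]boronic acid, via aryllithium 6 (not isolated), via lithium aryltrimethoxyborate 7 (not isolated)
Conditions: n-BuLi (1.1 equiv), THF, 0 °C → rt; B(OMe)3, −78 °C → rt; sat. aq. NH4Cl
Reagents that add atoms: n-butyllithium, [Li]CCCC (lithium of 6 and 7); trimethyl borate, COB(OC)OC; water, O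
Why: Directed ortho-metalation followed by electrophilic borylation, in which the two MOM ethers cooperatively guide n-BuLi to the C–H between them, B(OMe)3 traps the aryllithium as the ate complex and the near-neutral work-up hydrolyses the B–OMe bonds without harming the acetals.

**Step 5**
Reactants: 3 methyl 5-(benzyloxy)-2-iodo-3-methoxybenzoate; 8 [2,6-bis(methoxymethoxy)-4-methylphenyl]boronic acid; 9 carbon monoxide
Product: 10 methyl 5-(benzyloxy)-2-[2,6-bis(methoxymethoxy)-4-methylbenzoyl]-3-methoxybenzoate
Conditions: PdCl2(IPr)(3-chloropyridine) (5 mol %; IPr = 1,3-bis(2,6-diisopropylphenyl)imidazol-2-ylidene), Cs2CO3 (3 equiv), CO (4 bar), PhCl, 90 °C; 8 (2 equiv, in 1,4-dioxane) dosed by pump over 6 h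
Reagents that add atoms: carbon monoxide 9, [C-]#[O+]
Why: Zerovalent palladium released from the precatalyst adds oxidatively to the C–I bond of 3, CO inserts into the crowded aryl–palladium bond to give an aroyl complex of divalent palladium, the caesium boronate of 8 hands over ring B, and reductive elimination makes the second C–C bond and frees 10. The closest known reaction type is the carbonylative Suzuki–Miyaura coupling of 2,6-disubstituted aryl iodides to hindered diaryl ketones under NHC–palladium catalysis, and a ketone with four ortho substituents sits at the demanding end of that scope. No ring is closed and no stereocentre is created. The first selectivity needed is ketone over biaryl: the CO2Me and OMe groups beside palladium retard transmetalation at the aryl stage, migratory insertion relieves strain by moving the metal one atom away from the congested carbon, and CO pressure together with a low stationary concentration of 8 reinforces this order of events. The second is that transmetalation must outrun base-induced protodeboronation of the 2,6-dialkoxyarylboronic acid, which is addressed by a nearly anhydrous medium, by dosing an excess of 8 at the pace of catalyst turnover and by the bulky, strongly donating carbene that keeps the catalyst alive at 90 °C. The MOM ethers, the benzyl ether and the methyl ester are inert to Cs2CO3 in chlorobenzene.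

**Step 6**
Reactants: 10 methyl 5-(benzyloxy)-2-[2,6-bis(methoxymethoxy)-4-methylbenzoyl]-3-methoxybenzoate
Product: 11 methyl 5-(benzyloxy)-2-(2,6-dihydroxy-4-methylbenzoyl)-3-methoxybenzoate
Conditions: HCl (1.25 M in MeOH), MeOH, 40 °C
Reagents that add atoms: none
Why: Acid-catalysed acetal exchange (MOM cleavage) passes both CH2 units to the solvent, the methyl ester can only undergo degenerate transesterification in methanol, and the benzyl ether and the ketone are stable to dilute HCl.

**Step 7**
Reactants: 11 methyl 5-(benzyloxy)-2-(2,6-dihydroxy-4-methylbenzoyl)-3-methoxybenzoate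
Product: 12 methyl 2-[2-(acetyloxy)-6-hydroxy-4-methylbenzoyl]-5-(benzyloxy)-3-methoxybenzoate
Conditions: Ac2O (1.0 equiv, slow addition), pyridine (3 equiv), CH2Cl2, 0 °C
Reagents that add atoms: acetic anhydride, CC(=O)OC(C)=O
Why: O-Acetylation (acyl transfer) of one of two equivalent phenols, in which only one ring B hydroxyl at a time can chelate the ketone oxygen, the free one is acylated, the survivor is then held in a strong O–H···O=C hydrogen bond that lowers its nucleophilicity, and the ring A oxygen is masked as its benzyl ether.

**Step 8**
Reactants: 12 methyl 2-[2-(acetyloxy)-6-hydroxy-4-methylbenzoyl]-5-(benzyloxy)-3-methoxybenzoate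
Product: 13 penibenzophenone C, methyl 2-[2-(acetyloxy)-6-hydroxy-4-methylbenzoyl]-5-hydroxy-3-methoxybenzoate
Conditions: H2 (1 atm), 10% Pd/C, EtOAc, rt
Reagents that add atoms: none
Why: Catalytic hydrogenolysis of the benzylic C–O bond in an aprotic solvent, so that the aryl acetate is not solvolysed, while the chelated ketone shielded by four ortho substituents should resist reduction at 1 atm.

**Compound list**
1 | methyl 3-hydroxy-5-methoxybenzoate | COC(=O)c1cc(O)cc(OC)c1 | starting material
2 | methyl 5-hydroxy-2-iodo-3-methoxybenzoate | COC(=O)c1cc(O)cc(OC)c1I | intermediate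
3 | methyl 5-(benzyloxy)-2-iodo-3-methoxybenzoate | COC(=O)c1cc(OCc2ccccc2)cc(OC)c1I | intermediate
4 | orcinol (5-methylbenzene-1,3-diol) | Cc1cc(O)cc(O)c1 | starting material
5 | 1,3-bis(methoxymethoxy)-5-methylbenzene | COCOc1cc(C)cc(OCOC)c1 | intermediate
6 | [2,6-bis(methoxymethoxy)-4-methylphenyl]lithium | [Li]c1c(OCOC)cc(C)cc1OCOC | intermediate
7 | lithium [2,6-bis(methoxymethoxy)-4-methylphenyl]trimethoxyborate | [Li+].CO[B-](OC)(OC)c1c(OCOC)cc(C)cc1OCOC | intermediate
8 | [2,6-bis(methoxymethoxy)-4-methylphenyl]boronic acid | COCOc1cc(C)cc(OCOC)c1B(O)O | intermediate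
9 | carbon monoxide | [C-]#[O+] | starting material
10 | methyl 5-(benzyloxy)-2-[2,6-bis(methoxymethoxy)-4-methylbenzoyl]-3-methoxybenzoate | COC(=O)c1cc(OCc2ccccc2)cc(OC)c1C(=O)c1c(OCOC)cc(C)cc1OCOC | intermediate
11 | methyl 5-(benzyloxy)-2-(2,6-dihydroxy-4-methylbenzoyl)-3-methoxybenzoate | COC(=O)c1cc(OCc2ccccc2)cc(OC)c1C(=O)c1c(O)cc(C)cc1O | intermediate
12 | methyl 2-[2-(acetyloxy)-6-hydroxy-4-methylbenzoyl]-5-(benzyloxy)-3-methoxybenzoate | COC(=O)c1cc(OCc2ccccc2)cc(OC)c1C(=O)c1c(O)cc(C)cc1OC(C)=O | intermediate
13 | penibenzophenone C | COC(=O)c1cc(O)cc(OC)c1C(=O)c1c(O)cc(C)cc1OC(C)=O | target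

**Step count**
- Total step count: 8.
- Longest linear sequence: 6 steps (1 → 2 → 3 → 10 → 11 → 12 → 13; the branch 4 → 5 → 8 → 10 → 13 is equally long).

**Steps most likely to fail**

1. Step 5.
   - Risk: transmetalation or reductive elimination may stall at the aroyl–palladium centre, which is flanked on both sides. Protodeboronation of the boron partner, coupling without CO uptake, or hydrolytic capture of the aroyl complex could then take over.
   - Fallback: it sets out from 3 and from aryllithium 6, and returns at 10. The ketone carbon is brought in at the aldehyde level and the bridge is oxidised afterwards.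
   - Iodide 3 undergoes iodine–magnesium exchange with i-PrMgCl·LiCl (THF, −40 °C) to [4-(benzyloxy)-2-methoxy-6-(methoxycarbonyl)phenyl]magnesium chloride F1. Quenching with DMF gives methyl 5-(benzyloxy)-2-formyl-3-methoxybenzoate F2.
   - Aryllithium 6, generated from 5 as in step 4, adds to the small and electrophilic formyl carbon at −78 °C. The alkoxide closes onto the neighbouring ester to give racemic 6-(benzyloxy)-3-[2,6-bis(methoxymethoxy)-4-methylphenyl]-4-methoxy-2-benzofuran-1(3H)-one F3.
   - Deprotonation of the doubly benzylic C3–H with KN(SiMe3)2 (THF, −78 °C) and hydroxylation with 2-(phenylsulfonyl)-3-phenyloxaziridine gives the lactol. Its open tautomer is 5-(benzyloxy)-2-[2,6-bis(methoxymethoxy)-4-methylbenzoyl]-3-methoxybenzoic acid F4.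
   - Carboxylate alkylation (MeI, K2CO3, DMF) then gives the normal methyl ester 10.

2. Step 1.
   - Risk: regiocontrol may be lost through attack of the iodinating agent ortho to the phenol (para to the methoxy group, or between the two oxygens). Double iodination is also possible.
   - Fallback: it sets out from 1 and returns at 2. Electronic para-direction is replaced by steric blocking.
   - Phenol 1 is silylated (i-Pr3SiCl, imidazole, DMF) to methyl 3-methoxy-5-[(triisopropylsilyl)oxy]benzoate F5. Both carbons next to the bulky silyl ether are now shielded.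
   - Iodination (NIS, cat. CF3CO2H, MeCN) should therefore take the only open activated site and give methyl 2-iodo-3-methoxy-5-[(triisopropylsilyl)oxy]benzoate F6.
   - Bu4NF (THF, 0 °C) then releases 2.

3. Step 7.
   - Risk: over-acylation or incomplete conversion, because the distinction between the first and the second acetyl transfer rests only on hydrogen bonding.
   - Fallback: it sets out from 11 and returns at 12. The monoacetate is approached from the other side.
   - Exhaustive acetylation (excess Ac2O, pyridine, cat. DMAP, rt) gives methyl 5-(benzyloxy)-2-[2,6-bis(acetyloxy)-4-methylbenzoyl]-3-methoxybenzoate F7.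
   - Controlled methanolysis (K2CO3, 1.0 equiv, MeOH/CH2Cl2, −20 °C) removes one acetyl group. The chelated phenoxide formed first carries a negative charge next to the remaining acetate and should slow the second cleavage, so the reaction can be stopped at 12.

**Further compounds**
F1 | step 5 | [4-(benzyloxy)-2-methoxy-6-(methoxycarbonyl)phenyl]magnesium chloride | COC(=O)c1cc(OCc2ccccc2)cc(OC)c1[Mg]Cl
F2 | step 5 | methyl 5-(benzyloxy)-2-formyl-3-methoxybenzoate | COC(=O)c1cc(OCc2ccccc2)cc(OC)c1C=O
F3 | step 5 | rac-6-(benzyloxy)-3-[2,6-bis(methoxymethoxy)-4-methylphenyl]-4-methoxy-2-benzofuran-1(3H)-one | O=C1OC(c2c(OCOC)cc(C)cc2OCOC)c2c(OC)cc(OCc3ccccc3)cc12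
F4 | step 5 | 5-(benzyloxy)-2-[2,6-bis(methoxymethoxy)-4-methylbenzoyl]-3-methoxybenzoic acid | OC(=O)c1cc(OCc2ccccc2)cc(OC)c1C(=O)c1c(OCOC)cc(C)cc1OCOC
F5 | step 1 | methyl 3-methoxy-5-[(triisopropylsilyl)oxy]benzoate | COC(=O)c1cc(OC)cc(O[Si](C(C)C)(C(C)C)C(C)C)c1
F6 | step 1 | methyl 2-iodo-3-methoxy-5-[(triisopropylsilyl)oxy]benzoate | COC(=O)c1cc(O[Si](C(C)C)(C(C)C)C(C)C)cc(OC)c1I
F7 | step 7 | methyl 5-(benzyloxy)-2-[2,6-bis(acetyloxy)-4-methylbenzoyl]-3-methoxybenzoate | COC(=O)c1cc(OCc2ccccc2)cc(OC)c1C(=O)c1c(OC(C)=O)cc(C)cc1OC(C)=O
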